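**Plan**

- Retrosynthesis, side chain first: the epoxide oxygen is removed (C13=C14 of an E-allylic alcohol), then C14–C15 and C13–C16 (carbometalation of an alkyne), then C13≡C14 (homologation of a C13 aldehyde made from an allyl group), then C8=C17 (from a C8 ketone).
- Key cut: C10–C20 and C9–C11 together. In labdane numbering the angular methyl C20 and the chain carbon C11 sit on the β- and α-carbons of the C8 carbonyl, so both come from the ring-B enone C8(=O)–C9=C10 at the ring fusion.
- The enone is cut at C9=C10 (aldol condensation), C5–C6 (Michael addition to methyl vinyl ketone) and C4–C19 (conjugate arylation of 3-methylcyclohexenone, phenyl as latent carboxyl).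
- Forward: ring A is the starting cyclohexenone; ring B is closed by the aldol condensation; the key step adds C20 and the allyl chain without closing a ring; the chain is then grown and epoxidised last.
- Stereochemistry: C4 from the chiral copper catalyst; C5 from C4 (attack anti to phenyl); C10 and C9 from C4/C5 through the cis-fused bicycle; the E-alkene from syn-carboalumination; C13/C14 from D-(−)-diethyl tartrate.

Key step: step 6

Remark: labdane numbering is used for all intermediates (ring A = C1–C5, C10; ring B = C5–C10); in step 1 the ligand antipode is taken to be the one that gives the S quaternary centre.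

**Route**

Step 1
Reactants: 1 3-methylcyclohex-2-en-1-one; 2 phenyllithium
Product: 4 trimethyl{[(3S)-3-methyl-3-phenylcyclohex-1-en-1-yl]oxy}silane, via aluminium enolate 3 (not isolated)
Conditions: PhLi, Me2AlCl, pentane/Et2O, −78 → 22 °C (gives PhAlMe2); Cu(O2CC4H3S) (10 mol %), chiral aminophosphine ligand (SimplePhos type, 11 mol %), Et2O, −10 °C; then Me3SiOTf, −10 → 22 °C
Reagents that add atoms: trimethylsilyl trifluoromethanesulfonate, C[Si](C)(C)OS(=O)(=O)C(F)(F)F
Why: Copper-catalysed asymmetric conjugate addition of an arylalane to a β-methyl cyclohexenone is an established way to aryl(methyl) quaternary centres, the ligand antipode fixing S at the future C4, and O-silylation of the aluminium enolate locks the enolate between C10 and C5, a regiochemistry that deprotonation of the ketone would not give.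

Step 2
Reactants: 4 trimethyl{[(3S)-3-methyl-3-phenylcyclohex-1-en-1-yl]oxy}silane; 5 methyl vinyl ketone (but-3-en-2-one)
Product: 6 (2R,3S)-3-methyl-2-(3-oxobutyl)-3-phenylcyclohexan-1-one
Conditions: TiCl4, Ti(Oi-Pr)4, CH2Cl2, −78 °C; aq. K2CO3
Reagents that add atoms: none
Why: Mukaiyama–Michael addition; in the half-chair enol ether phenyl should take the pseudoaxial site beside the geminal methyl (as in 1-methyl-1-phenylcyclohexane) and shield that face, so C5 attacks the titanium-activated enone along the axial trajectory anti to phenyl, placing the oxobutyl chain trans to phenyl (H5 cis to the future carboxyl) under kinetic control.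

Step 3
Reactants: 6 (2R,3S)-3-methyl-2-(3-oxobutyl)-3-phenylcyclohexan-1-one
Product: 7 (1S,2R)-1-methyl-3-oxo-2-(3-oxobutyl)cyclohexane-1-carboxylic acid
Conditions: RuCl3 (5 mol %), NaIO4, CCl4/MeCN/H2O, 22 °C
Reagents that add atoms: sodium periodate, [Na+].[O-]I(=O)(=O)=O; water, O
Why: Catalytic RuO4 oxidation (RuCl3/NaIO4) degrades a phenyl ring to the carboxylic acid of its ipso carbon; the benzylic carbon is quaternary, saturated ketones are inert, and the weakly acidic two-phase medium should not enolise C5, so both stereocentres are kept.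

Step 4
Reactants: 7 (1S,2R)-1-methyl-3-oxo-2-(3-oxobutyl)cyclohexane-1-carboxylic acid
Product: 8 methyl (1S,2R)-1-methyl-3-oxo-2-(3-oxobutyl)cyclohexane-1-carboxylate
Conditions: Me3SiCHN2, MeOH/PhMe, 0 → 22 °C
Reagents that add atoms: (trimethylsilyl)diazomethane, C[Si](C)(C)C=[N+]=[N-]
Why: Methyl esterification with (trimethylsilyl)diazomethane alkylates the carboxylate oxygen under neutral conditions, which suits the hindered acid and avoids base-induced epimerisation at C5 or premature aldol reaction.

Step 5
Reactants: 8 methyl (1S,2R)-1-methyl-3-oxo-2-(3-oxobutyl)cyclohexane-1-carboxylate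
Product: 9 methyl (1S,8aS)-1-methyl-6-oxo-1,2,3,4,6,7,8,8a-octahydronaphthalene-1-carboxylate
Conditions: NaOMe, MeOH, 0 → 22 °C
Reagents that add atoms: none
Why: Intramolecular aldol condensation (the ring-closing half of a Robinson annulation): the methyl ketone enolate (C9) adds to the ring ketone C10 to close six-membered ring B and E1cB dehydration gives the conjugated enone; the C5–H beside the quaternary C4 should be removed more slowly than the methyl and methylene protons, so its configuration carries through, and the neopentyl ester resists methoxide.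

Step 6
Reactants: 9 methyl (1S,8aS)-1-methyl-6-oxo-1,2,3,4,6,7,8,8a-octahydronaphthalene-1-carboxylate; 10 lithium dimethylcuprate; 11 allyl bromide
Product: 13 methyl (1S,4aS,5R,8aS)-1,4a-dimethyl-6-oxo-5-(prop-2-en-1-yl)decahydronaphthalene-1-carboxylate, via lithium enolate 12 (not isolated)
Conditions: Me2CuLi (from MeLi, CuI), Et2O, −20 → 0 °C; then allyl bromide, THF/DMPU, −30 → 0 °C; aq. NH4Cl/NH3
Reagents that add atoms: none
Why: The Gilman cuprate adds 1,4 to the enone through a copper π-complex and a β-cuprio enolate, reductive elimination forms C10–C20 and leaves the lithium enolate fixed between C8 and C9, and allyl bromide then alkylates C9 by SN2 to form C9–C11; the closest known reaction type is conjugate methylation of ring-fusion octalones to cis-fused angular-methyl decalones with alkylation of the resulting enolate. No ring is closed, so no mode of closure applies. C10 is controlled by ring A: the axial trajectory leading to the trans fusion would bring the entering methyl syn-axial to the axial C4 methyl and to H2, so methyl should enter on the H5 face and the fusion be cis. C9 is controlled by the cis-fused enolate: ring A with its quaternary C4 screens the concave face, while on the convex C20 face the chair-like axial approach, anti to the C10–C1 bond, meets only H5 and H7, so allyl should end up cis to C20. The step needs C-alkylation at C9 before the enolate equilibrates towards C7, and no attack on the ester; the regiospecific in-situ enolate, the high SN2 reactivity of allyl bromide in THF/DMPU and the cuprate-inert neopentyl ester should secure this.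

Step 7
Reactants: 13 methyl (1S,4aS,5R,8aS)-1,4a-dimethyl-6-oxo-5-(prop-2-en-1-yl)decahydronaphthalene-1-carboxylate
Product: 14 methyl (1S,4aR,5S,8aS)-1,4a-dimethyl-6-methylidene-5-(prop-2-en-1-yl)decahydronaphthalene-1-carboxylate
Conditions: Zn, CH2Br2, TiCl4, THF/CH2Cl2, 0 → 22 °C
Reagents that add atoms: dibromomethane, BrCBr
Why: Takai–Lombardo methylenation; the zinc/titanium methylene reagent is non-basic, so the epimerisable C9 next to the carbonyl is not touched, it accepts hindered enolisable ketones, and it leaves the ester alone, unlike titanocene methylidene reagents.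

Step 8
Reactants: 14 methyl (1S,4aR,5S,8aS)-1,4a-dimethyl-6-methylidene-5-(prop-2-en-1-yl)decahydronaphthalene-1-carboxylate
Product: 16 methyl (1S,4aR,5S,8aS)-5-(3-hydroxypropyl)-1,4a-dimethyl-6-methylidenedecahydronaphthalene-1-carboxylate, via trialkylborane 15 (not isolated)
Conditions: Sia2BH (from BH3·SMe2, 2-methylbut-2-ene), THF, 0 °C; then NaOH, H2O2, 0 → 22 °C
Reagents that add atoms: hydrogen peroxide, OO
Why: Hydroboration–oxidation with disiamylborane; the bulky dialkylborane adds anti-Markovnikov to the monosubstituted allyl terminus much faster than to the 1,1-disubstituted C8 methylene next to the branched C9, and alkaline peroxide replaces boron by hydroxyl with the hindered ester intact.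

Step 9
Reactants: 16 methyl (1S,4aR,5S,8aS)-5-(3-hydroxypropyl)-1,4a-dimethyl-6-methylidenedecahydronaphthalene-1-carboxylate
Product: 17 methyl (1S,4aR,5S,8aS)-1,4a-dimethyl-6-methylidene-5-(3-oxopropyl)decahydronaphthalene-1-carboxylate
Conditions: TEMPO (10 mol %), PhI(OAc)2, CH2Cl2, 22 °C
Reagents that add atoms: none
Why: Oxoammonium-mediated (TEMPO/PhI(OAc)2) oxidation of a primary alcohol stops at the aldehyde and does not touch the alkene or the ester.

Step 10
Reactants: 17 methyl (1S,4aR,5S,8aS)-1,4a-dimethyl-6-methylidene-5-(3-oxopropyl)decahydronaphthalene-1-carboxylate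
Product: 18 methyl (1S,4aR,5S,8aS)-5-(but-3-yn-1-yl)-1,4a-dimethyl-6-methylidenedecahydronaphthalene-1-carboxylate
Conditions: MeC(O)C(N2)P(O)(OMe)2, K2CO3, MeOH, 0 → 22 °C
Reagents that add atoms: dimethyl (1-diazo-2-oxopropyl)phosphonate, CC(=O)C(=[N+]=[N-])P(=O)(OC)OC
Why: Seyferth–Gilbert homologation with the Ohira–Bestmann reagent; the diazomethylphosphonate anion formed in situ olefinates the aldehyde and the diazoalkene loses N2 with a 1,2-hydride shift, giving the terminal alkyne (C14 added) under mild carbonate conditions.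

Step 11
Reactants: 18 methyl (1S,4aR,5S,8aS)-5-(but-3-yn-1-yl)-1,4a-dimethyl-6-methylidenedecahydronaphthalene-1-carboxylate
Product: 21 methyl (1S,4aR,5S,8aS)-5-[(3E)-5-hydroxy-3-methylpent-3-en-1-yl]-1,4a-dimethyl-6-methylidenedecahydronaphthalene-1-carboxylate, via alkenylalane 19 (not isolated), via lithium alkenylaluminate 20 (not isolated)
Conditions: Me3Al, Cp2ZrCl2 (25 mol %), CH2Cl2, 0 → 22 °C; volatiles removed; n-BuLi, THF, −78 °C; (CH2O)n, −78 → 22 °C; aq. potassium sodium tartrate
Reagents that add atoms: trimethylaluminium, C[Al](C)C; paraformaldehyde (as formaldehyde), C=O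
Why: Negishi zirconium-catalysed carboalumination adds methyl and aluminium syn across the terminal alkyne with methyl on the internal carbon C13, and the derived aluminate is hydroxymethylated by formaldehyde with retention, so the trisubstituted alkene should form as the E isomer; the isolated 1,1-disubstituted alkene is inert and the neopentyl ester should tolerate Me3Al and the brief stoichiometric n-BuLi treatment at −78 °C.

Step 12
Reactants: 21 methyl (1S,4aR,5S,8aS)-5-[(3E)-5-hydroxy-3-methylpent-3-en-1-yl]-1,4a-dimethyl-6-methylidenedecahydronaphthalene-1-carboxylate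
Product: 22 methyl (1S,4aR,5S,8aS)-5-{2-[(2R,3R)-3-(hydroxymethyl)-2-methyloxiran-2-yl]ethyl}-1,4a-dimethyl-6-methylidenedecahydronaphthalene-1-carboxylate (CNP0175926.1)
Conditions: Ti(Oi-Pr)4 (10 mol %), D-(−)-diethyl tartrate (12 mol %), t-BuOOH, 4 Å MS, CH2Cl2, −20 °C
Reagents that add atoms: tert-butyl hydroperoxide, CC(C)(C)OO
Why: Katsuki–Sharpless asymmetric epoxidation; the titanium tartrate complex delivers oxygen only to the allylic alcohol, and D-(−)-diethyl tartrate selects the face of the E-alkene that gives the (13R,14R) epoxide (the mirror image of the sense known for L-(+)-tartrate with E-3-methylalk-2-en-1-ols), the reagent overriding the remote ring stereocentres and leaving the C8 methylene untouched.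

**Compound list**

1 | 3-methylcyclohex-2-en-1-one | CC1=CC(=O)CCC1 | starting material
2 | phenyllithium | [Li]c1ccccc1 | starting material
3 | dimethylaluminium (3S)-3-methyl-3-phenylcyclohex-1-en-1-olate (aluminium enolate, not isolated) | C[Al](C)OC1=C[C@@](C)(c2ccccc2)CCC1 | intermediate
4 | trimethyl{[(3S)-3-methyl-3-phenylcyclohex-1-en-1-yl]oxy}silane | C[Si](C)(C)OC1=C[C@@](C)(c2ccccc2)CCC1 | intermediate
5 | methyl vinyl ketone (but-3-en-2-one) | CC(=O)C=C | starting material
6 | (2R,3S)-3-methyl-2-(3-oxobutyl)-3-phenylcyclohexan-1-one (oxobutyl trans to phenyl) | CC(=O)CC[C@H]1C(=O)CCC[C@]1(C)c2ccccc2 | intermediate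
7 | (1S,2R)-1-methyl-3-oxo-2-(3-oxobutyl)cyclohexane-1-carboxylic acid | CC(=O)CC[C@H]1C(=O)CCC[C@]1(C)C(=O)O | intermediate
8 | methyl (1S,2R)-1-methyl-3-oxo-2-(3-oxobutyl)cyclohexane-1-carboxylate | CC(=O)CC[C@H]1C(=O)CCC[C@]1(C)C(=O)OC | intermediate
9 | methyl (1S,8aS)-1-methyl-6-oxo-1,2,3,4,6,7,8,8a-octahydronaphthalene-1-carboxylate (C8 ketone, C9=C10 alkene, H5 cis to the ester) | O=C1CC[C@H]2C(=C1)CCC[C@]2(C)C(=O)OC | intermediate
10 | lithium dimethylcuprate | [Li+].C[Cu-]C | starting material
11 | allyl bromide (3-bromoprop-1-ene) | C=CCBr | starting material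
12 | lithium (4aS,5S,8aS)-5-(methoxycarbonyl)-5,8a-dimethyl-3,4,4a,5,6,7,8,8a-octahydronaphthalen-2-olate (C8–C9 lithium enolate, not isolated) | [Li]OC1CC[C@H]2[C@](C)(CCC[C@]2(C)C(=O)OC)C=1 | intermediate
13 | methyl (1S,4aS,5R,8aS)-1,4a-dimethyl-6-oxo-5-(prop-2-en-1-yl)decahydronaphthalene-1-carboxylate (cis-fused; H5, C20, allyl and ester on one face) | O=C1CC[C@H]2[C@](C)(CCC[C@]2(C)C(=O)OC)[C@H]1CC=C | intermediate
14 | methyl (1S,4aR,5S,8aS)-1,4a-dimethyl-6-methylidene-5-(prop-2-en-1-yl)decahydronaphthalene-1-carboxylate | C=C1CC[C@H]2[C@](C)(CCC[C@]2(C)C(=O)OC)[C@H]1CC=C | intermediate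
15 | methyl (1S,4aR,5S,8aS)-5-{3-[bis(3-methylbutan-2-yl)boranyl]propyl}-1,4a-dimethyl-6-methylidenedecahydronaphthalene-1-carboxylate (not isolated) | C=C1CC[C@H]2[C@](C)(CCC[C@]2(C)C(=O)OC)[C@H]1CCCB(C(C)C(C)C)C(C)C(C)C | intermediate
16 | methyl (1S,4aR,5S,8aS)-5-(3-hydroxypropyl)-1,4a-dimethyl-6-methylidenedecahydronaphthalene-1-carboxylate | C=C1CC[C@H]2[C@](C)(CCC[C@]2(C)C(=O)OC)[C@H]1CCCO | intermediate
17 | methyl (1S,4aR,5S,8aS)-1,4a-dimethyl-6-methylidene-5-(3-oxopropyl)decahydronaphthalene-1-carboxylate | C=C1CC[C@H]2[C@](C)(CCC[C@]2(C)C(=O)OC)[C@H]1CCC=O | intermediate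
18 | methyl (1S,4aR,5S,8aS)-5-(but-3-yn-1-yl)-1,4a-dimethyl-6-methylidenedecahydronaphthalene-1-carboxylate | C=C1CC[C@H]2[C@](C)(CCC[C@]2(C)C(=O)OC)[C@H]1CCC#C | intermediate
19 | methyl (1S,4aR,5S,8aS)-5-[(3E)-4-(dimethylalumanyl)-3-methylbut-3-en-1-yl]-1,4a-dimethyl-6-methylidenedecahydronaphthalene-1-carboxylate (not isolated) | C=C1CC[C@H]2[C@](C)(CCC[C@]2(C)C(=O)OC)[C@H]1CC/C(C)=C/[Al](C)C | intermediate
20 | lithium butyl(dimethyl)aluminate of 19 (not isolated) | C=C1CC[C@H]2[C@](C)(CCC[C@]2(C)C(=O)OC)[C@H]1CC/C(C)=C/[Al-](C)(C)CCCC.[Li+] | intermediate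
21 | methyl (1S,4aR,5S,8aS)-5-[(3E)-5-hydroxy-3-methylpent-3-en-1-yl]-1,4a-dimethyl-6-methylidenedecahydronaphthalene-1-carboxylate | C=C1CC[C@H]2[C@](C)(CCC[C@]2(C)C(=O)OC)[C@H]1CC/C(C)=C/CO | intermediate
22 | methyl (1S,4aR,5S,8aS)-5-{2-[(2R,3R)-3-(hydroxymethyl)-2-methyloxiran-2-yl]ethyl}-1,4a-dimethyl-6-methylidenedecahydronaphthalene-1-carboxylate (CNP0175926.1) | C=C1CC[C@H]2[C@](C)(CCC[C@]2(C)C(=O)OC)[C@H]1CC[C@@]1(C)O[C@@H]1CO | target

**Step count and risks**

Total step count: 12. Longest linear sequence: 12 steps (from 1 to 22).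

The three steps most likely to fail:

Step 2 (Mukaiyama–Michael addition). Lewis-acid oligomerisation of methyl vinyl ketone may outrun attack by the neopentyl C5, or the facial discrimination between phenyl and methyl may be incomplete. The fallback replaces the conjugate addition by an SN2 alkylation with a masked butanone. It sets out from 4: MeLi (THF, 0 °C) cleaves the silyl ether to the regiodefined enolate, lithium (3S)-3-methyl-3-phenylcyclohex-1-en-1-olate F1. This is alkylated at the allylic chloride of (E)-1,3-dichlorobut-2-ene (Wichterle reagent), again axially and anti to phenyl, to give (2R,3S)-2-[(2E)-3-chlorobut-2-en-1-yl]-3-methyl-3-phenylcyclohexan-1-one F2. Hydrolysis of the vinyl chloride (Hg(O2CCF3)2, MeNO2, then aqueous HCl) unmasks the methyl ketone, and the route is rejoined at 6.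

Step 6 (conjugate methylation and allylation). C-alkylation at the hindered C9 may be slow, so that proton transfer between enolate and product scrambles the enolate towards C7, or over-alkylation and O-allylation compete. The fallback keeps the same two bonds but delivers allyl through a palladium π-allyl ion pair. It sets out from 9: after the same Me2CuLi addition, enolate 12 is O-acylated with allyl chloroformate (THF/DMPU, −78 °C) to give the allyl enol carbonate, methyl (1S,4aS,8aS)-1,4a-dimethyl-6-{[(prop-2-en-1-yloxy)carbonyl]oxy}-1,2,3,4,4a,7,8,8a-octahydronaphthalene-1-carboxylate F3. Pd(PPh3)4 (zerovalent palladium, catalytic) in THF then effects Tsuji decarboxylative allylation, which forms the C9–C11 bond regiospecifically at the carbon that carried the carbonate and on the convex face. The route is rejoined at 13.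

Step 11 (carboalumination and hydroxymethylation). The organoaluminium and organolithium reagents may attack the C19 ester, or the aluminate may be captured incompletely by formaldehyde. The fallback avoids organoaluminium chemistry and builds the alkene by olefination. It sets out from aldehyde 17: MeMgBr (THF, −78 °C) gives methyl (1S,4aR,5S,8aS)-5-(3-hydroxybutyl)-1,4a-dimethyl-6-methylidenedecahydronaphthalene-1-carboxylate F4 (both carbinol epimers). Dess–Martin oxidation gives the methyl ketone, methyl (1S,4aR,5S,8aS)-1,4a-dimethyl-6-methylidene-5-(3-oxobutyl)decahydronaphthalene-1-carboxylate F5. Horner–Wadsworth–Emmons olefination with triethyl phosphonoacetate and NaH gives the E-enoate, methyl (1S,4aR,5S,8aS)-5-[(3E)-5-ethoxy-3-methyl-5-oxopent-3-en-1-yl]-1,4a-dimethyl-6-methylidenedecahydronaphthalene-1-carboxylate F6, to be separated from its Z isomer. i-Bu2AlH (CH2Cl2, −78 °C) should reduce the unhindered conjugated ethyl ester in preference to the neopentyl methyl ester, and the route is rejoined at 21.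

Further compounds
F1 | step 2 | lithium (3S)-3-methyl-3-phenylcyclohex-1-en-1-olate | [Li]OC1=C[C@@](C)(c2ccccc2)CCC1
F2 | step 2 | (2R,3S)-2-[(2E)-3-chlorobut-2-en-1-yl]-3-methyl-3-phenylcyclohexan-1-one | Cl/C(C)=C/C[C@H]1C(=O)CCC[C@]1(C)c2ccccc2
F3 | step 6 | methyl (1S,4aS,8aS)-1,4a-dimethyl-6-{[(prop-2-en-1-yloxy)carbonyl]oxy}-1,2,3,4,4a,7,8,8a-octahydronaphthalene-1-carboxylate | C=CCOC(=O)OC1CC[C@H]2[C@](C)(CCC[C@]2(C)C(=O)OC)C=1
F4 | step 11 | methyl (1S,4aR,5S,8aS)-5-(3-hydroxybutyl)-1,4a-dimethyl-6-methylidenedecahydronaphthalene-1-carboxylate (carbinol epimers) | C=C1CC[C@H]2[C@](C)(CCC[C@]2(C)C(=O)OC)[C@H]1CCC(C)O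
F5 | step 11 | methyl (1S,4aR,5S,8aS)-1,4a-dimethyl-6-methylidene-5-(3-oxobutyl)decahydronaphthalene-1-carboxylate | C=C1CC[C@H]2[C@](C)(CCC[C@]2(C)C(=O)OC)[C@H]1CCC(C)=O
F6 | step 11 | methyl (1S,4aR,5S,8aS)-5-[(3E)-5-ethoxy-3-methyl-5-oxopent-3-en-1-yl]-1,4a-dimethyl-6-methylidenedecahydronaphthalene-1-carboxylate | C=C1CC[C@H]2[C@](C)(CCC[C@]2(C)C(=O)OC)[C@H]1CC/C(C)=C/C(=O)OCC
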